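**Retrosynthetic overview**
- Target ⇐ mono-O-demethylation of (2R)-1-(3,5-dimethoxyphenyl)heptadecan-2-ol; the two methoxy groups are equivalent, so only one product can form.
- C4–C5 bond ⇐ Wittig olefination of a β-silyloxy aldehyde (C1–C4 plus aryl) with a C13 ylide, then hydrogenation.
- Stereocentre ⇐ ketoreductase reduction of the prochiral β-keto ester ethyl 4-(3,5-dimethoxyphenyl)-3-oxobutanoate.
- β-Keto ester ⇐ (3,5-dimethoxyphenyl)acetic acid + Meldrum's acid, then ethanolysis.
- Rings: none is formed; the benzene ring is bought intact.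

Assumption: the SMILES is read as the (R)-carbinol, i.e. 3-[(2R)-2-hydroxyheptadecyl]-5-methoxyphenol; the ketoreductase is taken from a commercial screening panel.

**Route**

Step 1
Reactants: 1 (3,5-dimethoxyphenyl)acetic acid; 2 Meldrum's acid (2,2-dimethyl-1,3-dioxane-4,6-dione)
Product: 3 5-[2-(3,5-dimethoxyphenyl)-1-hydroxyethylidene]-2,2-dimethyl-1,3-dioxane-4,6-dione (enol form of the C5-acyl Meldrum's acid)
Conditions: DCC (1.1 equiv), DMAP (1.2 equiv), CH2Cl2, 0 °C → rt; filter, wash with aq. KHSO4
Reagents that add atoms: none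
Why: DCC/DMAP activation of the acid followed by C-acylation of the strongly acidic Meldrum's acid at C5 (Oikawa–Yonemitsu acylation) gives the stable enolised adduct in high yield.

Step 2
Reactants: 3 acyl Meldrum's acid
Product: 5 ethyl 4-(3,5-dimethoxyphenyl)-3-oxobutanoate, via acylketene 4 (not isolated)
Conditions: EtOH, reflux, 3 h
Reagents that add atoms: ethanol, CCO
Why: On heating, the acyl Meldrum's acid loses acetone and CO2 by cycloreversion to an α-oxoketene that ethanol traps as the β-keto ester (Oikawa–Yonemitsu ethanolysis).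

Step 3
Reactants: 5 ethyl 4-(3,5-dimethoxyphenyl)-3-oxobutanoate
Product: 6 ethyl (3S)-4-(3,5-dimethoxyphenyl)-3-hydroxybutanoate
Conditions: (S)-selective ketoreductase (NADPH-dependent), NADP+ (cat.), i-PrOH (15% v/v), KH2PO4/K2HPO4 buffer pH 7.0, MgSO4 (2 mM), 30 °C
Reagents that add atoms: none
Why: Enzymatic asymmetric ketone reduction by a ketoreductase, for which 4-aryl-3-oxobutanoates are a benchmark substrate class, delivers hydride from NADPH to one carbonyl face and sets the only stereocentre as (S) (the future C2 (R) of the target, the descriptor changing only through CIP priorities), while i-PrOH recycles the cofactor.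

Step 4
Reactants: 6 ethyl (3S)-4-(3,5-dimethoxyphenyl)-3-hydroxybutanoate
Product: 7 ethyl (3S)-3-[(tert-butyldimethylsilyl)oxy]-4-(3,5-dimethoxyphenyl)butanoate
Conditions: TBSCl (1.3 equiv), imidazole (2.5 equiv), DMF, rt
Reagents that add atoms: tert-butyldimethylsilyl chloride (TBSCl), CC(C)(C)[Si](C)(C)Cl
Why: Imidazole-promoted silylation (Corey protocol) caps the secondary alcohol so that it neither consumes hydride or ylide nor undergoes retro-aldol or elimination later, and it does not touch the stereocentre.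

Step 5
Reactants: 7 silyl ether ester
Product: 8 (3S)-3-[(tert-butyldimethylsilyl)oxy]-4-(3,5-dimethoxyphenyl)butanal
Conditions: i-Bu2AlH (DIBAL-H, 1.1 equiv), CH2Cl2, −78 °C; then aq. potassium sodium tartrate (KNaC4H4O6)
Reagents that add atoms: none
Why: In this partial ester reduction one equivalent of DIBAL-H adds once at −78 °C and the aluminium hemiacetal, stabilised by the β-silyloxy group, survives until work-up, where it collapses to the aldehyde.

Step 6
Reactants: 9 1-bromotridecane
Product: 10 tridecyl(triphenyl)phosphonium bromide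
Conditions: PPh3 (1.05 equiv), MeCN, reflux, 48 h; triturate with Et2O
Reagents that add atoms: triphenylphosphine, c1ccc(cc1)P(c1ccccc1)c1ccccc1
Why: SN2 quaternisation of triphenylphosphine by a primary alkyl bromide gives the Wittig salt cleanly.

Step 7
Reactants: 8 (3S)-3-[(tert-butyldimethylsilyl)oxy]-4-(3,5-dimethoxyphenyl)butanal; 10 tridecyl(triphenyl)phosphonium bromide
Product: 12 tert-butyl{[(2R,4Z)-1-(3,5-dimethoxyphenyl)heptadec-4-en-2-yl]oxy}dimethylsilane, via phosphonium ylide 11 (not isolated)
Conditions: 10 (1.3 equiv), NaN(SiMe3)2 (1.25 equiv), THF, −78 → 0 °C; then 8, −78 °C → rt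
Reagents that add atoms: none
Why: Wittig olefination with a non-stabilised ylide is fast at −78 °C, which outruns β-elimination of the silyloxy group, and gives mainly the Z-alkene, whose geometry is irrelevant because it is hydrogenated next.

Step 8
Reactants: 12 silyl-protected alkene
Product: 13 tert-butyl{[(2R)-1-(3,5-dimethoxyphenyl)heptadecan-2-yl]oxy}dimethylsilane
Conditions: H2 (1 atm), 10% Pd/C, EtOAc, rt
Reagents that add atoms: none
Why: Heterogeneous catalytic hydrogenation saturates the isolated disubstituted alkene of either geometry without affecting the aryl ethers, the silyl ether or the homoallylic stereocentre.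

Step 9
Reactants: 13 saturated silyl ether
Product: 14 (2R)-1-(3,5-dimethoxyphenyl)heptadecan-2-ol
Conditions: HF (48% aq.), MeCN, rt (polypropylene vessel)
Reagents that add atoms: none
Why: Fluoride-driven desilylation (strong Si–F bond) frees the secondary alcohol without breaking any bond to the stereocentre and leaves the aryl methyl ethers intact.

Step 10
Reactants: 14 (2R)-1-(3,5-dimethoxyphenyl)heptadecan-2-ol
Product: 15 3-[(2R)-2-hydroxyheptadecyl]-5-methoxyphenol
Conditions: NaSEt (4 equiv), DMF, 150 °C, 3 h; then 1 M HCl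
Reagents that add atoms: none
Why: SN2 demethylation of an aryl methyl ether by ethanethiolate in hot DMF (Feutrill–Mirrington conditions) stops after one ether because the phenoxide formed deactivates the second, the two methoxy groups are equivalent so one product results, and the carbinol stereocentre is inert.

**Compound list**
1 | (3,5-dimethoxyphenyl)acetic acid | COc1cc(CC(=O)O)cc(OC)c1 | starting material
2 | Meldrum's acid (2,2-dimethyl-1,3-dioxane-4,6-dione) | CC1(C)OC(=O)CC(=O)O1 | starting material
3 | 5-[2-(3,5-dimethoxyphenyl)-1-hydroxyethylidene]-2,2-dimethyl-1,3-dioxane-4,6-dione | COc1cc(CC(O)=C2C(=O)OC(C)(C)OC2=O)cc(OC)c1 | intermediate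
4 | 4-(3,5-dimethoxyphenyl)but-1-ene-1,3-dione (acylketene) | COc1cc(CC(=O)C=C=O)cc(OC)c1 | intermediate
5 | ethyl 4-(3,5-dimethoxyphenyl)-3-oxobutanoate | CCOC(=O)CC(=O)Cc1cc(OC)cc(OC)c1 | intermediate
6 | ethyl (3S)-4-(3,5-dimethoxyphenyl)-3-hydroxybutanoate | CCOC(=O)C[C@@H](O)Cc1cc(OC)cc(OC)c1 | intermediate
7 | ethyl (3S)-3-[(tert-butyldimethylsilyl)oxy]-4-(3,5-dimethoxyphenyl)butanoate | CCOC(=O)C[C@@H](O[Si](C)(C)C(C)(C)C)Cc1cc(OC)cc(OC)c1 | intermediate
8 | (3S)-3-[(tert-butyldimethylsilyl)oxy]-4-(3,5-dimethoxyphenyl)butanal | O=CC[C@@H](O[Si](C)(C)C(C)(C)C)Cc1cc(OC)cc(OC)c1 | intermediate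
9 | 1-bromotridecane | CCCCCCCCCCCCCBr | starting material
10 | tridecyl(triphenyl)phosphonium bromide | CCCCCCCCCCCCC[P+](c1ccccc1)(c1ccccc1)c1ccccc1.[Br-] | intermediate
11 | triphenyl(tridecylidene)phosphorane (ylide) | CCCCCCCCCCCCC=P(c1ccccc1)(c1ccccc1)c1ccccc1 | intermediate
12 | tert-butyl{[(2R,4Z)-1-(3,5-dimethoxyphenyl)heptadec-4-en-2-yl]oxy}dimethylsilane | CCCCCCCCCCCC/C=C\C[C@@H](O[Si](C)(C)C(C)(C)C)Cc1cc(OC)cc(OC)c1 | intermediate
13 | tert-butyl{[(2R)-1-(3,5-dimethoxyphenyl)heptadecan-2-yl]oxy}dimethylsilane | CCCCCCCCCCCCCCC[C@@H](O[Si](C)(C)C(C)(C)C)Cc1cc(OC)cc(OC)c1 | intermediate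
14 | (2R)-1-(3,5-dimethoxyphenyl)heptadecan-2-ol | CCCCCCCCCCCCCCC[C@@H](O)Cc1cc(OC)cc(OC)c1 | intermediate
15 | 3-[(2R)-2-hydroxyheptadecyl]-5-methoxyphenol | CCCCCCCCCCCCCCC[C@@H](O)Cc1cc(O)cc(OC)c1 | target

**Step count and risks**
Total steps: 10. Longest linear sequence: 9 (steps 1, 2, 3, 4, 5, 7, 8, 9, 10; step 6 is a one-step side branch).

Three steps most likely to fail:

Step 3 (no panel enzyme gives both useful activity and at least 98% ee on 5). The fallback sets out from 5 and comes back at 6. It replaces the enzyme by a Noyori asymmetric hydrogenation of the β-keto ester: RuCl2[(S)-BINAP] (0.2 mol%), H2 (6–10 bar), EtOH, 60–80 °C. The (S)-ligand gives the (S)-hydroxy ester 6, typically in about 94–97% ee for 4-aryl-acetoacetates, and the ee is raised by recrystallising the solid alcohol 14 later. This fallback makes no new compound (F0).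

Step 5 (over-reduction to the alcohol, or a β-silyloxy aldehyde 8 that eliminates before or during the Wittig step). The fallback sets out from 7 and comes back at 13, so it avoids the aldehyde and bypasses steps 5, 7 and 8. Ester 7 is reduced fully with LiBH4 (THF/MeOH, 0 °C → rt) to (3S)-3-[(tert-butyldimethylsilyl)oxy]-4-(3,5-dimethoxyphenyl)butan-1-ol F1. TsCl, Et3N and catalytic DMAP in CH2Cl2 at 0 °C convert it into (3S)-3-[(tert-butyldimethylsilyl)oxy]-4-(3,5-dimethoxyphenyl)butyl 4-methylbenzenesulfonate F2. Bromide 9 and Mg turnings in THF give tridecylmagnesium bromide F3, which is coupled with F2 under Li2CuCl4 catalysis (THF, −78 °C → rt, Fouquet–Schlosser sp3–sp3 coupling) to give 13 directly.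

Step 10 (incomplete reaction or some double demethylation at a late stage). The fallback sets out from 14 and comes back at 15. BBr3 (4 equiv, CH2Cl2, −78 → 0 °C, then aq. NaHCO3) cleaves both methyl ethers to 5-[(2R)-2-hydroxyheptadecyl]benzene-1,3-diol F4; the secondary alcohol is carried as its borate and released on work-up. F4 is then mono-methylated on a phenolic oxygen with MeI (1.0 equiv) and K2CO3 in acetone at reflux. This gives 15 in a statistical 45–50% per pass; recovered F4 and over-methylated 14 are both recycled.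

**Further compounds**
F0 | step 3 | none | none
F1 | step 5 | (3S)-3-[(tert-butyldimethylsilyl)oxy]-4-(3,5-dimethoxyphenyl)butan-1-ol | OCC[C@@H](O[Si](C)(C)C(C)(C)C)Cc1cc(OC)cc(OC)c1
F2 | step 5 | (3S)-3-[(tert-butyldimethylsilyl)oxy]-4-(3,5-dimethoxyphenyl)butyl 4-methylbenzenesulfonate | Cc1ccc(cc1)S(=O)(=O)OCC[C@@H](O[Si](C)(C)C(C)(C)C)Cc1cc(OC)cc(OC)c1
F3 | step 5 | tridecylmagnesium bromide | CCCCCCCCCCCCC[Mg]Br
F4 | step 10 | 5-[(2R)-2-hydroxyheptadecyl]benzene-1,3-diol | CCCCCCCCCCCCCCC[C@@H](O)Cc1cc(O)cc(O)c1
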